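## Retrosynthetic overview

1. Daucane numbering is used: five-membered ring C1(Me, quaternary)–C2–C3–C4(OH, iPr)–C5(H); seven-membered ring C5–C6(O-vanilloyl)–C7=C8(Me)–C9(OH)–C10–C1. The last events are a Mitsunobu esterification that inverts the 6-epi alcohol with O-silylated vanillic acid, then global desilylation.
2. Key disconnection: the cyclopentane is cut at C1–C2 and C3–C4. Both bonds come from one hydrogen-atom-transfer-initiated radical conjugate addition/aldol [3+2] annulation of acrolein with cycloheptene 14 (exocyclic C1=CH2, isobutyryl on C5); the surplus formyl group on C3 is then removed by decarbonylation.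
3. Enabling feature: in the five-membered ring the methyl-bearing quaternary carbon C1 and the tertiary carbinol C4 (OH, isopropyl) stand 1,3 to each other across the ring-fusion carbon C5, joined only by the unsubstituted C2–C3 bridge. C1 therefore maps onto a tertiary radical from a 1,1-disubstituted alkene (the hydrogen transfer also makes the methyl), C4 onto a ketone aldol acceptor, and C2–C3 onto an enal.
4. Cycloheptene 14 comes from ring-closing metathesis (C7=C8) of aldol 13. C9 is set by a catalytic asymmetric allylation of methacrolein and C5/C6 by a reagent-controlled syn boron aldol with acrolein; C1 and C4 (and the transient C3) are relayed from these by substrate control in the key step.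
5. Ring order: seven-membered ring first (metathesis), five-membered ring second (key annulation).

Key step: step 8

Assumption (reagent sense): (−)-Ipc2BOTf is taken to deliver its Z-enol borinate to the Si face of an aldehyde and (R)-BINOL/Ti(OiPr)4 to give the (R)-carbinol from an enal; if either sense were the reverse, the antipodal reagent would be used and nothing else would change.

## Route

Step 1
Reactants: 1 3-chloro-2-(chloromethyl)prop-1-ene
Product: 2 tributyl[2-(chloromethyl)prop-2-en-1-yl]stannane
Conditions: Bu3SnH, LiN(iPr)2, THF, −78 to 0 °C; then 1 (3 equiv), −78 °C to rt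
Reagents that add atoms: tributylstannyllithium, [Li][Sn](CCCC)(CCCC)CCCC (made in the flask from tributyltin hydride and LiN(iPr)2)
Why: Nucleophilic substitution of one allylic chloride by the stannyl anion (SN2 or SN2′, both give the same product), with the excess of dichloride 1 suppressing double substitution.

Step 2
Reactants: 2 tributyl[2-(chloromethyl)prop-2-en-1-yl]stannane; 3 2-methylprop-2-enal (methacrolein)
Product: 4 (3R)-5-(chloromethyl)-2-methylhexa-1,5-dien-3-ol
Conditions: (R)-BINOL (20 mol%), Ti(OiPr)4 (10 mol%), 4 Å MS, CH2Cl2, −20 °C; aq NaHCO3 work-up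
Reagents that add atoms: none
Why: Keck catalytic asymmetric allylation, in which the allylstannane adds 1,2 to the enal under the chiral BINOL–titanium Lewis acid, so the C9 carbinol (R) is set by catalyst control while the allylic chloride is untouched.

Step 3
Reactants: 4 (3R)-5-(chloromethyl)-2-methylhexa-1,5-dien-3-ol
Product: 5 tert-butyl{[(3R)-5-(chloromethyl)-2-methylhexa-1,5-dien-3-yl]oxy}dimethylsilane
Conditions: TBSCl, imidazole, DMF, rt
Reagents that add atoms: tert-butyldimethylsilyl chloride (TBSCl), CC(C)(C)[Si](C)(C)Cl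
Why: Standard silylation of the secondary alcohol, which protects the future C9 hydroxyl up to step 12 and prevents cyclisation of the alkoxide onto the allylic chloride.

Step 4
Reactants: 5 tert-butyl{[(3R)-5-(chloromethyl)-2-methylhexa-1,5-dien-3-yl]oxy}dimethylsilane; 6 2-methylpropanal
Product: 8 (7R)-7-[(tert-butyldimethylsilyl)oxy]-2,8-dimethyl-5-methylidenenon-8-en-3-ol (both C3 epimers), via allylzinc chloride 7 (not isolated)
Conditions: Zn dust, THF/sat. aq NH4Cl, rt
Reagents that add atoms: none
Why: Zinc-mediated Barbier allylation under neutral aqueous conditions that spare the silyl ether; the 2-substituted allylzinc gives the same constitution from either terminus, and the new carbinol centre is oxidised in step 5, so its configuration does not matter.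

Step 5
Reactants: 8 (7R)-7-[(tert-butyldimethylsilyl)oxy]-2,8-dimethyl-5-methylidenenon-8-en-3-ol
Product: 9 (7R)-7-[(tert-butyldimethylsilyl)oxy]-2,8-dimethyl-5-methylidenenon-8-en-3-one
Conditions: Dess–Martin periodinane, NaHCO3, CH2Cl2, 0 °C
Reagents that add atoms: none
Why: Buffered Dess–Martin oxidation gives the β,γ-unsaturated ketone without acid or base that would move the alkene into conjugation.

Step 6
Reactants: 9 (7R)-7-[(tert-butyldimethylsilyl)oxy]-2,8-dimethyl-5-methylidenenon-8-en-3-one; 10 prop-2-enal (acrolein)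
Product: 13 (4S,7R)-7-[(tert-butyldimethylsilyl)oxy]-4-[(1R)-1-hydroxyprop-2-en-1-yl]-2,8-dimethyl-5-methylidenenon-8-en-3-one, via Z-enol borinate 11 (not isolated), via boron aldolate 12 (not isolated)
Conditions: (−)-Ipc2BOTf, iPr2NEt, CH2Cl2, −78 °C; then 10, −78 to −20 °C; then H2O2, MeOH, pH 7 buffer, 0 °C
Reagents that add atoms: none
Why: Reagent-controlled syn boron aldol reaction, in which the ketone is enolised at the doubly activated CH2 to the Z-enol diisopinocampheylborinate and this adds to acrolein through a chair transition state, so that C5 (S) and C6 (R) are set by the isopinocampheyl ligands and α-attack of the dienolate keeps the alkene as the exocyclic methylene.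

Step 7
Reactants: 13 (4S,7R)-7-[(tert-butyldimethylsilyl)oxy]-4-[(1R)-1-hydroxyprop-2-en-1-yl]-2,8-dimethyl-5-methylidenenon-8-en-3-one
Product: 14 1-[(1S,2R,5R)-5-[(tert-butyldimethylsilyl)oxy]-2-hydroxy-4-methyl-7-methylidenecyclohept-3-en-1-yl]-2-methylpropan-1-one
Conditions: second-generation Grubbs catalyst RuCl2(=CHPh)(PCy3)(H2IMes) (5–10 mol%), CH2Cl2 (high dilution), 40 °C
Reagents that add atoms: none
Why: Ring-closing metathesis of the vinyl and isopropenyl groups forms the trisubstituted C7=C8 bond of the seven-membered ring with loss of ethene, while the 1,1-disubstituted C1 methylene cannot close a ring of workable size and stays.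

Step 8
Reactants: 14 1-[(1S,2R,5R)-5-[(tert-butyldimethylsilyl)oxy]-2-hydroxy-4-methyl-7-methylidenecyclohept-3-en-1-yl]-2-methylpropan-1-one; 10 prop-2-enal (acrolein)
Product: 17 (2S,3R,3aS,4R,7R,8aR)-7-[(tert-butyldimethylsilyl)oxy]-3,4-dihydroxy-6,8a-dimethyl-3-(propan-2-yl)-1,2,3,3a,4,7,8,8a-octahydroazulene-2-carbaldehyde, via tertiary C1 radical 15 (not isolated), via aldehyde enolate 16 (not isolated)
Conditions: Fe(acac)3 (30 mol%), PhSiH3 (2.5 equiv), 10 (5 equiv), EtOH/(CH2OH)2, 0 °C to rt
Reagents that add atoms: none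
Why: An iron hydride formed from Fe(acac)3 and PhSiH3 transfers a hydrogen atom to the terminal carbon of the exocyclic 1,1-disubstituted alkene (this makes the C1 methyl group and the tertiary C1 radical 15), the radical adds to acrolein in a Giese addition (C1–C2), divalent iron reduces the α-formyl radical to enolate 16 (radical–polar crossover), and the enolate closes onto the isopropyl ketone in an intramolecular aldol addition (C3–C4, tertiary carbinol). The closest known reaction type is the hydrogen-atom-transfer-initiated radical conjugate addition–aldol annulation of alkene-tethered ketones with enals and enones, used here as a formal [3+2] annulation. The five-membered ring closes in the polar step as a 5-(enolexo)-exo-trig aldol cyclisation after an intermolecular radical addition, and gives the trans-fused bicyclo[5.3.0]decane. C1 is set by substrate control: the C5 acyl group, the C6 hydroxyl and the C9 silyloxy group all lie on one face of the cycloheptene, so acrolein should add to the other face, which puts C2 trans to the acyl carbon and the new methyl cis to it. C4 is set in the aldol transition state, in which the isopropyl group turns away from C6 (towards H5) and the carbonyl oxygen can hydrogen-bond to the C6 hydroxyl, so the new hydroxyl should end up cis to the angular methyl; C3 may form as either epimer because step 9 erases it. The step needs hydrogen-atom transfer to the exocyclic alkene and not to the ring alkene, which is secured by the lower reactivity of the trisubstituted alkene flanked by two oxygen-bearing carbons, and it needs radical trapping and aldol closure to outrun simple reduction, which is helped by an excess of the unhindered acceptor and by the 1,4-relation of radical carbon and ketone.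

Step 9
Reactants: 17 (2S,3R,3aS,4R,7R,8aR)-7-[(tert-butyldimethylsilyl)oxy]-3,4-dihydroxy-6,8a-dimethyl-3-(propan-2-yl)-1,2,3,3a,4,7,8,8a-octahydroazulene-2-carbaldehyde
Product: 18 (3R,3aS,4R,7R,8aR)-7-[(tert-butyldimethylsilyl)oxy]-6,8a-dimethyl-3-(propan-2-yl)-1,2,3,3a,4,7,8,8a-octahydroazulene-3,4-diol
Conditions: RhCl(PPh3)3 (1.1 equiv), toluene, 110 °C
Reagents that add atoms: none
Why: Tsuji–Wilkinson decarbonylation, in which monovalent rhodium inserts into the aldehyde C–H bond, extrudes CO and forms the C–H bond by reductive elimination under neutral conditions, so C3 becomes the required CH2.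

Step 10
Reactants: 19 4-hydroxy-3-methoxybenzoic acid (vanillic acid)
Product: 21 4-[(tert-butyldimethylsilyl)oxy]-3-methoxybenzoic acid, via bis-silyl derivative 20 (not isolated)
Conditions: TBSCl (2.2 equiv), imidazole, DMF, rt; then AcOH/H2O/THF, rt
Reagents that add atoms: tert-butyldimethylsilyl chloride (TBSCl), CC(C)(C)[Si](C)(C)Cl
Why: Silylation of both acidic OH groups followed by selective hydrolysis of the labile silyl ester leaves the phenol protected and the carboxylic acid free.

Step 11
Reactants: 18 (3R,3aS,4R,7R,8aR)-7-[(tert-butyldimethylsilyl)oxy]-6,8a-dimethyl-3-(propan-2-yl)-1,2,3,3a,4,7,8,8a-octahydroazulene-3,4-diol; 21 4-[(tert-butyldimethylsilyl)oxy]-3-methoxybenzoic acid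
Product: 23 (3R,3aS,4S,7R,8aR)-7-[(tert-butyldimethylsilyl)oxy]-3-hydroxy-6,8a-dimethyl-3-(propan-2-yl)-1,2,3,3a,4,7,8,8a-octahydroazulen-4-yl 4-[(tert-butyldimethylsilyl)oxy]-3-methoxybenzoate, via alkoxyphosphonium carboxylate 22 (not isolated)
Conditions: PPh3, DIAD, toluene, 0 °C to rt
Reagents that add atoms: none
Why: Mitsunobu esterification, in which the secondary allylic C6 hydroxyl is activated as the alkoxyphosphonium ion and displaced by the carboxylate with SN2 inversion, so the ester is installed and C6 is corrected to the target configuration in one step while the tertiary C4 hydroxyl does not react.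

Step 12
Reactants: 23 (3R,3aS,4S,7R,8aR)-7-[(tert-butyldimethylsilyl)oxy]-3-hydroxy-6,8a-dimethyl-3-(propan-2-yl)-1,2,3,3a,4,7,8,8a-octahydroazulen-4-yl 4-[(tert-butyldimethylsilyl)oxy]-3-methoxybenzoate
Product: 24 (3R,3aS,4S,7R,8aR)-3,7-dihydroxy-6,8a-dimethyl-3-(propan-2-yl)-1,2,3,3a,4,7,8,8a-octahydroazulen-4-yl 4-hydroxy-3-methoxybenzoate (CNP0189996.3)
Conditions: HF·pyridine, pyridine/THF, 0 °C to rt
Reagents that add atoms: none
Why: Fluoride-mediated cleavage of the aryl and the secondary alkyl silyl ethers under non-basic conditions leaves the benzoate ester and the allylic and tertiary alcohols intact.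

## Compound list

1 | 3-chloro-2-(chloromethyl)prop-1-ene | ClCC(=C)CCl | starting material
2 | tributyl[2-(chloromethyl)prop-2-en-1-yl]stannane | CCCC[Sn](CCCC)(CCCC)CC(=C)CCl | intermediate
3 | 2-methylprop-2-enal (methacrolein) | CC(=C)C=O | starting material
4 | (3R)-5-(chloromethyl)-2-methylhexa-1,5-dien-3-ol | CC(=C)[C@H](O)CC(=C)CCl | intermediate
5 | tert-butyl{[(3R)-5-(chloromethyl)-2-methylhexa-1,5-dien-3-yl]oxy}dimethylsilane | CC(=C)[C@H](O[Si](C)(C)C(C)(C)C)CC(=C)CCl | intermediate
6 | 2-methylpropanal (isobutyraldehyde) | CC(C)C=O | starting material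
7 | chloro{(4R)-4-[(tert-butyldimethylsilyl)oxy]-5-methyl-2-methylidenehex-5-en-1-yl}zinc (allylzinc chloride, not isolated) | Cl[Zn]CC(=C)C[C@@H](O[Si](C)(C)C(C)(C)C)C(C)=C | intermediate
8 | (7R)-7-[(tert-butyldimethylsilyl)oxy]-2,8-dimethyl-5-methylidenenon-8-en-3-ol (both C3 epimers) | CC(C)C(O)CC(=C)C[C@@H](O[Si](C)(C)C(C)(C)C)C(C)=C | intermediate
9 | (7R)-7-[(tert-butyldimethylsilyl)oxy]-2,8-dimethyl-5-methylidenenon-8-en-3-one | CC(C)C(=O)CC(=C)C[C@@H](O[Si](C)(C)C(C)(C)C)C(C)=C | intermediate
10 | prop-2-enal (acrolein) | C=CC=O | starting material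
11 | Z-enol diisopinocampheylborinate of ketone 9, (−)-Ipc series (not isolated) | CC(C)/C(OB([C@@H]1C[C@@H]2C[C@H]([C@H]1C)C2(C)C)[C@@H]1C[C@@H]2C[C@H]([C@H]1C)C2(C)C)=C/C(=C)C[C@@H](O[Si](C)(C)C(C)(C)C)C(C)=C | intermediate
12 | diisopinocampheylboron aldolate of 13 (boron on the new C6 oxygen, not isolated) | C=C[C@@H](OB([C@@H]1C[C@@H]2C[C@H]([C@H]1C)C2(C)C)[C@@H]1C[C@@H]2C[C@H]([C@H]1C)C2(C)C)[C@@H](C(=O)C(C)C)C(=C)C[C@@H](O[Si](C)(C)C(C)(C)C)C(C)=C | intermediate
13 | (4S,7R)-7-[(tert-butyldimethylsilyl)oxy]-4-[(1R)-1-hydroxyprop-2-en-1-yl]-2,8-dimethyl-5-methylidenenon-8-en-3-one | C=C[C@@H](O)[C@@H](C(=O)C(C)C)C(=C)C[C@@H](O[Si](C)(C)C(C)(C)C)C(C)=C | intermediate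
14 | 1-[(1S,2R,5R)-5-[(tert-butyldimethylsilyl)oxy]-2-hydroxy-4-methyl-7-methylidenecyclohept-3-en-1-yl]-2-methylpropan-1-one (acyl, hydroxyl and silyloxy groups all cis) | O[C@@H]1C=C(C)[C@H](O[Si](C)(C)C(C)(C)C)CC(=C)[C@@H]1C(=O)C(C)C | intermediate
15 | tertiary C1 radical from 14 (hydrogen added to the exocyclic CH2, not isolated) | O[C@@H]1C=C(C)[C@H](O[Si](C)(C)C(C)(C)C)C[C](C)[C@@H]1C(=O)C(C)C | intermediate
16 | iron-bound aldehyde enolate of the Giese adduct (shown as the enolate anion, not isolated) | O[C@@H]1C=C(C)[C@H](O[Si](C)(C)C(C)(C)C)C[C@@](C)(CC=C[O-])[C@@H]1C(=O)C(C)C | intermediate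
17 | (2S,3R,3aS,4R,7R,8aR)-7-[(tert-butyldimethylsilyl)oxy]-3,4-dihydroxy-6,8a-dimethyl-3-(propan-2-yl)-1,2,3,3a,4,7,8,8a-octahydroazulene-2-carbaldehyde (trans-fused; C2 of the azulene may be either epimer) | O[C@@H]1C=C(C)[C@H](O[Si](C)(C)C(C)(C)C)C[C@@]2(C)C[C@H](C=O)[C@@](O)(C(C)C)[C@H]12 | intermediate
18 | (3R,3aS,4R,7R,8aR)-7-[(tert-butyldimethylsilyl)oxy]-6,8a-dimethyl-3-(propan-2-yl)-1,2,3,3a,4,7,8,8a-octahydroazulene-3,4-diol | O[C@@H]1C=C(C)[C@H](O[Si](C)(C)C(C)(C)C)C[C@@]2(C)CC[C@@](O)(C(C)C)[C@H]12 | intermediate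
19 | 4-hydroxy-3-methoxybenzoic acid (vanillic acid) | COc1cc(C(=O)O)ccc1O | starting material
20 | tert-butyldimethylsilyl 4-[(tert-butyldimethylsilyl)oxy]-3-methoxybenzoate (not isolated) | COc1cc(C(=O)O[Si](C)(C)C(C)(C)C)ccc1O[Si](C)(C)C(C)(C)C | intermediate
21 | 4-[(tert-butyldimethylsilyl)oxy]-3-methoxybenzoic acid | COc1cc(C(=O)O)ccc1O[Si](C)(C)C(C)(C)C | intermediate
22 | triphenyl{[(3R,3aS,4R,7R,8aR)-7-[(tert-butyldimethylsilyl)oxy]-3-hydroxy-6,8a-dimethyl-3-(propan-2-yl)-1,2,3,3a,4,7,8,8a-octahydroazulen-4-yl]oxy}phosphonium 4-[(tert-butyldimethylsilyl)oxy]-3-methoxybenzoate (not isolated) | COc1cc(C(=O)[O-])ccc1O[Si](C)(C)C(C)(C)C.c1ccccc1[P+](c1ccccc1)(c1ccccc1)O[C@@H]1C=C(C)[C@H](O[Si](C)(C)C(C)(C)C)C[C@@]2(C)CC[C@@](O)(C(C)C)[C@H]12 | intermediate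
23 | (3R,3aS,4S,7R,8aR)-7-[(tert-butyldimethylsilyl)oxy]-3-hydroxy-6,8a-dimethyl-3-(propan-2-yl)-1,2,3,3a,4,7,8,8a-octahydroazulen-4-yl 4-[(tert-butyldimethylsilyl)oxy]-3-methoxybenzoate | COc1cc(C(=O)O[C@H]2C=C(C)[C@H](O[Si](C)(C)C(C)(C)C)C[C@@]3(C)CC[C@@](O)(C(C)C)[C@H]23)ccc1O[Si](C)(C)C(C)(C)C | intermediate
24 | (3R,3aS,4S,7R,8aR)-3,7-dihydroxy-6,8a-dimethyl-3-(propan-2-yl)-1,2,3,3a,4,7,8,8a-octahydroazulen-4-yl 4-hydroxy-3-methoxybenzoate | COc1cc(C(=O)O[C@H]2C=C(C)[C@H](O)C[C@@]3(C)CC[C@@](O)(C(C)C)[C@H]23)ccc1O | target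

## Step count and risks

Total step count: 12. Longest linear sequence: 11 steps (steps 1–9, 11 and 12; step 10 is a one-step side branch).

Steps most likely to fail:

Step 8. The cascade may stop after the radical addition, because protonation of the iron enolate can outrun the aldol ring closure. The fallback divides the event into two known operations. It sets out from 14: the same iron-hydride Giese coupling with acrolein is worked up at the open keto aldehyde 3-[(1R,2S,3R,6R)-6-[(tert-butyldimethylsilyl)oxy]-3-hydroxy-1,5-dimethyl-2-(2-methylpropanoyl)cyclohept-4-en-1-yl]propanal F1. This is then closed by a separate amine-catalysed intramolecular aldol reaction (pyrrolidine/AcOH or L-proline, enamine 5-enolexo aldolisation). The fallback comes back to the route at 17.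

Step 9. The heat needed for decarbonylation may cause retro-aldol opening of the β-hydroxy aldehyde or rhodium-hydride isomerisation of the allylic alcohol. The fallback replaces CO extrusion by a radical decarboxylation at room temperature. It sets out from 17: Pinnick oxidation (NaClO2, NaH2PO4, 2-methylbut-2-ene, tBuOH/H2O) should give (2S,3R,3aS,4R,7R,8aR)-7-[(tert-butyldimethylsilyl)oxy]-3,4-dihydroxy-6,8a-dimethyl-3-(propan-2-yl)-1,2,3,3a,4,7,8,8a-octahydroazulene-2-carboxylic acid F2. Visible-light hydrodecarboxylation (9-mesityl-10-methylacridinium photocatalyst, PhSSPh as hydrogen-atom shuttle, blue light) then removes the carboxyl group. The fallback comes back to the route at 18.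

Step 11. Elimination or SN2′ substitution may compete with SN2 displacement at the hindered C6 position next to the ring fusion. The fallback inverts C6 by oxidation and directed reduction instead of substitution. It sets out from 18: allylic oxidation with MnO2 should give (3R,3aR,7R,8aR)-7-[(tert-butyldimethylsilyl)oxy]-3-hydroxy-6,8a-dimethyl-3-(propan-2-yl)-2,3,3a,7,8,8a-hexahydroazulen-4(1H)-one F3. Hydroxyl-directed reduction with Me4NBH(OAc)3 delivers hydride from the face of the C4 hydroxyl and should give (3R,3aS,4S,7R,8aR)-7-[(tert-butyldimethylsilyl)oxy]-6,8a-dimethyl-3-(propan-2-yl)-1,2,3,3a,4,7,8,8a-octahydroazulene-3,4-diol F4. Steglich esterification (DCC, DMAP, CH2Cl2) with acid 21 then acylates the secondary hydroxyl with retention. The fallback comes back to the route at 23.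

Further compounds
F1 | step 8 | 3-[(1R,2S,3R,6R)-6-[(tert-butyldimethylsilyl)oxy]-3-hydroxy-1,5-dimethyl-2-(2-methylpropanoyl)cyclohept-4-en-1-yl]propanal | O[C@@H]1C=C(C)[C@H](O[Si](C)(C)C(C)(C)C)C[C@@](C)(CCC=O)[C@@H]1C(=O)C(C)C
F2 | step 9 | (2S,3R,3aS,4R,7R,8aR)-7-[(tert-butyldimethylsilyl)oxy]-3,4-dihydroxy-6,8a-dimethyl-3-(propan-2-yl)-1,2,3,3a,4,7,8,8a-octahydroazulene-2-carboxylic acid | O[C@@H]1C=C(C)[C@H](O[Si](C)(C)C(C)(C)C)C[C@@]2(C)C[C@H](C(=O)O)[C@@](O)(C(C)C)[C@H]12
F3 | step 11 | (3R,3aR,7R,8aR)-7-[(tert-butyldimethylsilyl)oxy]-3-hydroxy-6,8a-dimethyl-3-(propan-2-yl)-2,3,3a,7,8,8a-hexahydroazulen-4(1H)-one | O=C1C=C(C)[C@H](O[Si](C)(C)C(C)(C)C)C[C@@]2(C)CC[C@@](O)(C(C)C)[C@H]12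
F4 | step 11 | (3R,3aS,4S,7R,8aR)-7-[(tert-butyldimethylsilyl)oxy]-6,8a-dimethyl-3-(propan-2-yl)-1,2,3,3a,4,7,8,8a-octahydroazulene-3,4-diol | O[C@H]1C=C(C)[C@H](O[Si](C)(C)C(C)(C)C)C[C@@]2(C)CC[C@@](O)(C(C)C)[C@H]12
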